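**Plan**
- Retrosynthesis: the ether bond O1–C2 is cut first (back to a phenol/primary alcohol), the alcohol is traced to a 3-aryl-3,4-dihydrocoumarin, and in this lactone C3–C4 and O1–C2(acyl) are cut together.
- Enabling feature: ring C (O1, C2, C3, C4, C4a, C8a) is the ortho-quinone methide of ring A (C4=C4a–C8a=O1) capped by the two-carbon unit C2–C3, where C3 is the alpha carbon and C2 the carboxyl carbon of a ring B arylacetic acid.
- Both partners come from one aldehyde (8), made from 2,4-dihydroxybenzaldehyde by 4-O-prenylation, O2 silylation, aromatic Claisen rearrangement to C5 and O4 allylation.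
- Forward: rings A and B enter as arenes; ring C is closed as the lactone in the annulation, opened by hydride, re-closed as the cyclic ether, and the three allyl ethers are removed last.
- Stereochemistry: the only stereocentre, C3 (R), is set in the annulation by (R)-benzotetramisole and cannot epimerise once the lactone is reduced.

Key step: step 11

Assumption: the accepted model for isothiourea-bound (Z)-enolates (enolate oxygen syn to sulfur, attack anti to the phenyl group next to the acylated nitrogen) is taken to hold for this ortho-alkoxy arylacetyl unit; it assigns the (3R)-lactone to (R)-benzotetramisole, (2R)-2-phenyl-2,3-dihydroimidazo[2,1-b][1,3]benzothiazole, SMILES c1ccccc1[C@@H]1CN2c3ccccc3SC2=N1.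

**Step 1**
Reactants: 1 2,4-dihydroxybenzaldehyde; 2 1-bromo-3-methylbut-2-ene (prenyl bromide)
Product: 3 2-hydroxy-4-[(3-methylbut-2-en-1-yl)oxy]benzaldehyde
Conditions: K2CO3 (1.0 equiv), acetone, rt
Reagents that add atoms: none
Why: Williamson ether synthesis that should be selective for O4, because the 2-OH is held in a hydrogen bond to the formyl group and is the less acidic phenol, so one equivalent of mild base alkylates only the para oxygen.

**Step 2**
Reactants: 3 2-hydroxy-4-[(3-methylbut-2-en-1-yl)oxy]benzaldehyde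
Product: 4 4-[(3-methylbut-2-en-1-yl)oxy]-2-[(triisopropylsilyl)oxy]benzaldehyde
Conditions: i-Pr3SiCl, imidazole, DMF, rt to 40 °C
Reagents that add atoms: chlorotri(propan-2-yl)silane (TIPSCl), CC(C)[Si](Cl)(C(C)C)C(C)C
Why: Imidazole-promoted silylation of a phenol, which breaks the OH···O=C chelate that would steer the coming rearrangement to C3 and installs at the future O1 a bulky, heat-stable group that fluoride can later remove.

**Step 3**
Reactants: 4 4-[(3-methylbut-2-en-1-yl)oxy]-2-[(triisopropylsilyl)oxy]benzaldehyde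
Product: 6 4-hydroxy-5-(2-methylbut-3-en-2-yl)-2-[(triisopropylsilyl)oxy]benzaldehyde, via ortho-dienone 5 (not isolated)
Conditions: PhNEt2, 190 °C, sealed tube, argon, short reaction time
Reagents that add atoms: none
Why: Aromatic Claisen rearrangement ([3,3]-sigmatropic shift, then tautomerisation of dienone 5) of an aryl prenyl ether delivers the ortho 1,1-dimethylallyl phenol with allyl inversion, and C5 should be chosen over C3 because C3 lies between two oxygen substituents, one of them the bulky silyloxy group, and the unchelated ring has no bias towards C3.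

**Step 4**
Reactants: 6 4-hydroxy-5-(2-methylbut-3-en-2-yl)-2-[(triisopropylsilyl)oxy]benzaldehyde; 7 3-bromoprop-1-ene (allyl bromide)
Product: 8 4-(allyloxy)-5-(2-methylbut-3-en-2-yl)-2-[(triisopropylsilyl)oxy]benzaldehyde
Conditions: K2CO3, MeCN, 50 °C
Reagents that add atoms: none
Why: Williamson etherification of the only free phenol, which is acidic because it is para to the formyl group, under carbonate conditions mild enough to leave the hindered aryl silyl ether in place.

**Step 5**
Reactants: 8 4-(allyloxy)-5-(2-methylbut-3-en-2-yl)-2-[(triisopropylsilyl)oxy]benzaldehyde; 7 3-bromoprop-1-ene (allyl bromide)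
Product: 9 2,4-bis(allyloxy)-5-(2-methylbut-3-en-2-yl)benzaldehyde
Conditions: CsF, DMF, rt
Reagents that add atoms: none
Why: Fluoride-mediated desilylative O-alkylation (Williamson reaction of the caesium phenoxide formed in situ), which exchanges the silyl group for the allyl group that ring B needs to survive the fluoride of step 11.

**Step 6**
Reactants: 9 2,4-bis(allyloxy)-5-(2-methylbut-3-en-2-yl)benzaldehyde
Product: 11 2-[2,4-bis(allyloxy)-5-(2-methylbut-3-en-2-yl)phenyl]acetonitrile, via vinylformamide 10 (not isolated)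
Conditions: TosMIC, t-BuOK, DME, −40 °C; then MeOH, reflux
Reagents that add atoms: p-toluenesulfonylmethyl isocyanide (TosMIC), Cc1ccc(cc1)S(=O)(=O)C[N+]#[C-]
Why: Van Leusen reductive cyanation, in which the TosMIC anion adds to the aldehyde, the oxazoline opens to formamide 10, and methanolysis with loss of sulfinate gives the one-carbon-homologated nitrile without acid or metals that could touch the alkenes.

**Step 7**
Reactants: 11 2-[2,4-bis(allyloxy)-5-(2-methylbut-3-en-2-yl)phenyl]acetonitrile
Product: 12 2-[2,4-bis(allyloxy)-5-(2-methylbut-3-en-2-yl)phenyl]acetic acid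
Conditions: KOH, EtOH/H2O, reflux; then cold 1 M HCl to pH 3
Reagents that add atoms: water, O; potassium hydroxide, [K+].[OH-]
Why: Basic hydrolysis of an arylacetonitrile to the carboxylic acid, which aryl allyl ethers and the 1,1-dimethylallyl group tolerate, followed by brief cold acidification that is harmless because no free phenol sits next to the tertiary allyl group.

**Step 8**
Reactants: 12 2-[2,4-bis(allyloxy)-5-(2-methylbut-3-en-2-yl)phenyl]acetic acid
Product: 13 4-nitrophenyl 2-[2,4-bis(allyloxy)-5-(2-methylbut-3-en-2-yl)phenyl]acetate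
Conditions: 4-nitrophenol, DCC, DMAP (cat.), CH2Cl2, 0 °C to rt
Reagents that add atoms: 4-nitrophenol, Oc1ccc(cc1)[N+]([O-])=O
Why: Steglich-type carbodiimide esterification gives a storable active ester whose aryloxide leaving group allows fast acyl transfer to the isothiourea in step 11.

**Step 9**
Reactants: 8 4-(allyloxy)-5-(2-methylbut-3-en-2-yl)-2-[(triisopropylsilyl)oxy]benzaldehyde
Product: 14 {4-(allyloxy)-5-(2-methylbut-3-en-2-yl)-2-[(triisopropylsilyl)oxy]phenyl}methanol
Conditions: NaBH4, MeOH/THF, 0 °C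
Reagents that add atoms: none
Why: Borohydride reduction of an aromatic aldehyde to the benzylic alcohol, run cold and briefly so that the bulky silyl group does not migrate to the new alkoxide.

**Step 10**
Reactants: 14 {4-(allyloxy)-5-(2-methylbut-3-en-2-yl)-2-[(triisopropylsilyl)oxy]phenyl}methanol
Product: 15 [5-(allyloxy)-2-(bromomethyl)-4-(2-methylbut-3-en-2-yl)phenoxy]triisopropylsilane
Conditions: CBr4, PPh3, CH2Cl2, 0 °C; short pad of basic Al2O3; used at once as a THF solution
Reagents that add atoms: tetrabromomethane, BrC(Br)(Br)Br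
Why: Appel bromination converts the benzylic alcohol under neutral conditions, which spares the silyl ether and the alkenes, and the electron-rich bromide is not stored but carried straight into the annulation.

**Step 11**
Reactants: 15 [5-(allyloxy)-2-(bromomethyl)-4-(2-methylbut-3-en-2-yl)phenoxy]triisopropylsilane; 13 4-nitrophenyl 2-[2,4-bis(allyloxy)-5-(2-methylbut-3-en-2-yl)phenyl]acetate
Product: 18 (3R)-7-(allyloxy)-3-[2,4-bis(allyloxy)-5-(2-methylbut-3-en-2-yl)phenyl]-6-(2-methylbut-3-en-2-yl)chroman-2-one, via ortho-quinone methide 16 (not isolated), via ammonium enolate 17 (not isolated)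
Conditions: (R)-benzotetramisole (20 mol%), CsF, 18-crown-6, i-Pr2NEt, THF, 0 °C, syringe-pump addition of 15; pH 7 work-up
Reagents that add atoms: none
Why: The isothiourea is acylated by the 4-nitrophenyl ester and the acyl ammonium ion is deprotonated to the (Z)-ammonium enolate 17, while fluoride removes the silyl group of 15 and the phenoxide expels bromide to give ortho-quinone methide 16; C3 of 17 then adds to the exocyclic methylene carbon C4 of 16, which restores the aromaticity of ring A, and the freed phenoxide O1 attacks the acyl ammonium carbon C2 and releases the catalyst. The closest known reaction type is the Lewis-base-catalysed formal [4+2] annulation (Michael addition–lactonisation) of ammonium or azolium enolates with ortho-quinone methides generated in situ, which gives 3,4-dihydrocoumarins. Ring C closes by 6-exo-trig lactonisation after the intermolecular C3–C4 bond formation. C3 is the only new stereocentre and is controlled by the catalyst: in 17 the enolate oxygen lies syn to sulfur, the pseudo-axial phenyl group covers one face, and C4 arrives on the open face, which for the (R)-catalyst should give the (3R)-lactone. The step needs enantiofacial selectivity at the enolate, C- rather than O-attack, and cross-reaction rather than self-addition of 16; the active ester acylates the catalyst faster than it enolises on its own, slow addition of 15 keeps the unsubstituted methide at low concentration, and low temperature with little excess base protects the enolisable alpha-aryl lactone.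

**Step 12**
Reactants: 18 (3R)-7-(allyloxy)-3-[2,4-bis(allyloxy)-5-(2-methylbut-3-en-2-yl)phenyl]-6-(2-methylbut-3-en-2-yl)chroman-2-one
Product: 19 5-(allyloxy)-2-{(2R)-2-[2,4-bis(allyloxy)-5-(2-methylbut-3-en-2-yl)phenyl]-3-hydroxypropyl}-4-(2-methylbut-3-en-2-yl)phenol
Conditions: LiAlH4, THF, −20 to 0 °C, carried out directly after step 11
Reagents that add atoms: none
Why: Hydride reduction of the aryl ester (lactone) to the phenol and primary alcohol should outpace removal of the alpha proton, leaves allyl ethers and alkenes untouched, and turns C3 into a centre that can no longer enolise.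

**Step 13**
Reactants: 19 5-(allyloxy)-2-{(2R)-2-[2,4-bis(allyloxy)-5-(2-methylbut-3-en-2-yl)phenyl]-3-hydroxypropyl}-4-(2-methylbut-3-en-2-yl)phenol
Product: 20 (3R)-7-(allyloxy)-3-[2,4-bis(allyloxy)-5-(2-methylbut-3-en-2-yl)phenyl]-6-(2-methylbut-3-en-2-yl)chromane
Conditions: PPh3, DIAD, THF, 0 °C to rt, dilute
Reagents that add atoms: none
Why: Intramolecular Mitsunobu etherification (6-exo-tet attack of the only free phenol, O1, on the activated primary carbon C2) closes ring C without touching C3, and the allyl groups on ring B prevent its 2'-oxygen from competing.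

**Step 14**
Reactants: 20 (3R)-7-(allyloxy)-3-[2,4-bis(allyloxy)-5-(2-methylbut-3-en-2-yl)phenyl]-6-(2-methylbut-3-en-2-yl)chromane
Product: 21 Manuifolin E, (3R)-3-[2,4-dihydroxy-5-(2-methylbut-3-en-2-yl)phenyl]-6-(2-methylbut-3-en-2-yl)chroman-7-ol
Conditions: Pd(PPh3)4 (10 mol%), morpholine, degassed THF, rt; neutral work-up
Reagents that add atoms: none
Why: Tsuji–Trost-type deallylation, in which zerovalent palladium ionises the three aryl allyl ethers to pi-allyl complexes that morpholine traps, while the carbon-bound 1,1-dimethylallyl groups have no leaving group and stay, and the neutral medium avoids acid-induced cyclisation of the ortho-hydroxy tertiary allyl units.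

**Compound list**
1 | 2,4-dihydroxybenzaldehyde | O=Cc1ccc(O)cc1O | starting material
2 | 1-bromo-3-methylbut-2-ene (prenyl bromide) | CC(C)=CCBr | starting material
3 | 2-hydroxy-4-[(3-methylbut-2-en-1-yl)oxy]benzaldehyde | O=Cc1ccc(OCC=C(C)C)cc1O | intermediate
4 | 4-[(3-methylbut-2-en-1-yl)oxy]-2-[(triisopropylsilyl)oxy]benzaldehyde | O=Cc1ccc(OCC=C(C)C)cc1O[Si](C(C)C)(C(C)C)C(C)C | intermediate
5 | ortho-dienone, 5-(2-methylbut-3-en-2-yl)-4-oxo-2-[(triisopropylsilyl)oxy]cyclohexa-2,6-diene-1-carbaldehyde, racemic at C5 (not isolated) | O=CC1=CC(C(C)(C)C=C)C(=O)C=C1O[Si](C(C)C)(C(C)C)C(C)C | intermediate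
6 | 4-hydroxy-5-(2-methylbut-3-en-2-yl)-2-[(triisopropylsilyl)oxy]benzaldehyde | O=Cc1cc(C(C)(C)C=C)c(O)cc1O[Si](C(C)C)(C(C)C)C(C)C | intermediate
7 | 3-bromoprop-1-ene (allyl bromide) | C=CCBr | starting material
8 | 4-(allyloxy)-5-(2-methylbut-3-en-2-yl)-2-[(triisopropylsilyl)oxy]benzaldehyde | O=Cc1cc(C(C)(C)C=C)c(OCC=C)cc1O[Si](C(C)C)(C(C)C)C(C)C | intermediate
9 | 2,4-bis(allyloxy)-5-(2-methylbut-3-en-2-yl)benzaldehyde | O=Cc1cc(C(C)(C)C=C)c(OCC=C)cc1OCC=C | intermediate
10 | vinylformamide, N-{2-[2,4-bis(allyloxy)-5-(2-methylbut-3-en-2-yl)phenyl]-1-[(4-methylphenyl)sulfonyl]ethenyl}formamide, alkene geometry not defined (not isolated) | O=CNC(=Cc1cc(C(C)(C)C=C)c(OCC=C)cc1OCC=C)S(=O)(=O)c1ccc(C)cc1 | intermediate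
11 | 2-[2,4-bis(allyloxy)-5-(2-methylbut-3-en-2-yl)phenyl]acetonitrile | N#CCc1cc(C(C)(C)C=C)c(OCC=C)cc1OCC=C | intermediate
12 | 2-[2,4-bis(allyloxy)-5-(2-methylbut-3-en-2-yl)phenyl]acetic acid | OC(=O)Cc1cc(C(C)(C)C=C)c(OCC=C)cc1OCC=C | intermediate
13 | 4-nitrophenyl 2-[2,4-bis(allyloxy)-5-(2-methylbut-3-en-2-yl)phenyl]acetate | O=C(Cc1cc(C(C)(C)C=C)c(OCC=C)cc1OCC=C)Oc1ccc([N+](=O)[O-])cc1 | intermediate
14 | {4-(allyloxy)-5-(2-methylbut-3-en-2-yl)-2-[(triisopropylsilyl)oxy]phenyl}methanol | OCc1cc(C(C)(C)C=C)c(OCC=C)cc1O[Si](C(C)C)(C(C)C)C(C)C | intermediate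
15 | [5-(allyloxy)-2-(bromomethyl)-4-(2-methylbut-3-en-2-yl)phenoxy]triisopropylsilane | BrCc1cc(C(C)(C)C=C)c(OCC=C)cc1O[Si](C(C)C)(C(C)C)C(C)C | intermediate
16 | ortho-quinone methide, 3-(allyloxy)-6-methylidene-4-(2-methylbut-3-en-2-yl)cyclohexa-2,4-dien-1-one (not isolated) | C=C1C=C(C(C)(C)C=C)C(OCC=C)=CC1=O | intermediate
17 | ammonium enolate, (Z)-2-[2,4-bis(allyloxy)-5-(2-methylbut-3-en-2-yl)phenyl]-1-[(2R)-2-phenyl-2,3-dihydroimidazo[2,1-b][1,3]benzothiazol-1-ium-1-yl]ethen-1-olate (not isolated) | [O-]/C(=C\c1cc(C(C)(C)C=C)c(OCC=C)cc1OCC=C)[N+]1=C2Sc3ccccc3N2C[C@H]1c1ccccc1 | intermediate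
18 | (3R)-7-(allyloxy)-3-[2,4-bis(allyloxy)-5-(2-methylbut-3-en-2-yl)phenyl]-6-(2-methylbut-3-en-2-yl)chroman-2-one | C=CCOc1cc2c(cc1C(C)(C)C=C)C[C@H](c1cc(C(C)(C)C=C)c(OCC=C)cc1OCC=C)C(=O)O2 | intermediate
19 | 5-(allyloxy)-2-{(2R)-2-[2,4-bis(allyloxy)-5-(2-methylbut-3-en-2-yl)phenyl]-3-hydroxypropyl}-4-(2-methylbut-3-en-2-yl)phenol | C=CCOc1cc(O)c(cc1C(C)(C)C=C)C[C@H](c1cc(C(C)(C)C=C)c(OCC=C)cc1OCC=C)CO | intermediate
20 | (3R)-7-(allyloxy)-3-[2,4-bis(allyloxy)-5-(2-methylbut-3-en-2-yl)phenyl]-6-(2-methylbut-3-en-2-yl)chromane | C=CCOc1cc2c(cc1C(C)(C)C=C)C[C@H](c1cc(C(C)(C)C=C)c(OCC=C)cc1OCC=C)CO2 | intermediate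
21 | Manuifolin E, (3R)-3-[2,4-dihydroxy-5-(2-methylbut-3-en-2-yl)phenyl]-6-(2-methylbut-3-en-2-yl)chroman-7-ol | C=CC(C)(C)c1cc2c(cc1O)OC[C@@H](c1cc(C(C)(C)C=C)c(O)cc1O)C2 | target

**Step count and risks**
Total steps: 14. Longest linear sequence: 12 steps (steps 1–8, then 11–14); the ring A branch (steps 9 and 10) joins at step 11.

Steps most likely to fail:

1. Step 11. What may go wrong is loss of enantiopurity, either by an uncatalysed background addition of the free ester enolate or by enolisation of the alpha-aryl lactone after it has formed. The methide may also be consumed by self-addition, and the catalyst by N-benzylation. The fallback is an auxiliary-controlled alkylation that sets out from 12 and 15 and comes back at 19. Acid 12 is activated with pivaloyl chloride and Et3N and joined to (R)-4-benzyl-1,3-oxazolidin-2-one (LiCl, THF) to give (4R)-4-benzyl-3-{[2,4-bis(allyloxy)-5-(2-methylbut-3-en-2-yl)phenyl]acetyl}-1,3-oxazolidin-2-one F1. Its chelated sodium (Z)-enolate (NaN(SiMe3)2, THF, −78 °C) should be alkylated by bromide 15 on the face away from the benzyl group to give (4R)-3-{(2R)-3-{4-(allyloxy)-5-(2-methylbut-3-en-2-yl)-2-[(triisopropylsilyl)oxy]phenyl}-2-[2,4-bis(allyloxy)-5-(2-methylbut-3-en-2-yl)phenyl]propanoyl}-4-benzyl-1,3-oxazolidin-2-one F2. LiBH4 (THF, 0 °C) then cleaves the auxiliary reductively to (2R)-3-{4-(allyloxy)-5-(2-methylbut-3-en-2-yl)-2-[(triisopropylsilyl)oxy]phenyl}-2-[2,4-bis(allyloxy)-5-(2-methylbut-3-en-2-yl)phenyl]propan-1-ol F3, and Bu4NF in THF removes the silyl group to give diol 19.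

2. Step 3. What may go wrong is fragmentation of the prenyl ether to the phenol at the temperature needed, onward "abnormal" rearrangement of the free ortho-(1,1-dimethylallyl)phenol, or transfer of the silyl group from O2 to the newly freed O4. The fallback traps the phenol as an ester as it forms; it sets out from 3 and comes back at 8. Aldehyde 3 is acylated (butyric anhydride, pyridine, DMAP) to 2-formyl-5-[(3-methylbut-2-en-1-yl)oxy]phenyl butanoate F4, in which O2 again cannot chelate. Heating F4 in PhNEt2 with butyric anhydride should give 4-formyl-6-(2-methylbut-3-en-2-yl)-1,3-phenylene dibutanoate F5, because the rearranged phenol is esterified before it can react further. K2CO3 in MeOH cleaves both esters to 2,4-dihydroxy-5-(2-methylbut-3-en-2-yl)benzaldehyde F6. The para oxygen is then alkylated selectively with allyl bromide 7 (K2CO3, acetone) to give 4-(allyloxy)-2-hydroxy-5-(2-methylbut-3-en-2-yl)benzaldehyde F7, and silylation (i-Pr3SiCl, imidazole, DMF) gives 8.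

3. Step 10. What may go wrong is ionisation of the electron-rich benzylic bromide during its preparation or transfer (self-alkylation, hydrolysis on the adsorbent), or quaternisation of PPh3 by the product. The fallback avoids the halide; it sets out from 14 and comes back at 18. Acetylation of 14 (Ac2O, pyridine, DMAP) gives {4-(allyloxy)-5-(2-methylbut-3-en-2-yl)-2-[(triisopropylsilyl)oxy]phenyl}methyl acetate F8, which can be purified and stored. In step 11 it takes the place of 15: fluoride desilylation followed by 1,4-elimination of acetate should generate the same methide 16, which enolate 17 intercepts to give 18, and no alkylating halide is present to quench the catalyst.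

**Further compounds**
F1 | step 11 | (4R)-4-benzyl-3-{[2,4-bis(allyloxy)-5-(2-methylbut-3-en-2-yl)phenyl]acetyl}-1,3-oxazolidin-2-one | O=C(Cc1cc(C(C)(C)C=C)c(OCC=C)cc1OCC=C)N1[C@H](Cc2ccccc2)COC1=O
F2 | step 11 | (4R)-3-{(2R)-3-{4-(allyloxy)-5-(2-methylbut-3-en-2-yl)-2-[(triisopropylsilyl)oxy]phenyl}-2-[2,4-bis(allyloxy)-5-(2-methylbut-3-en-2-yl)phenyl]propanoyl}-4-benzyl-1,3-oxazolidin-2-one | O=C([C@H](Cc1cc(C(C)(C)C=C)c(OCC=C)cc1O[Si](C(C)C)(C(C)C)C(C)C)c1cc(C(C)(C)C=C)c(OCC=C)cc1OCC=C)N1[C@H](Cc2ccccc2)COC1=O
F3 | step 11 | (2R)-3-{4-(allyloxy)-5-(2-methylbut-3-en-2-yl)-2-[(triisopropylsilyl)oxy]phenyl}-2-[2,4-bis(allyloxy)-5-(2-methylbut-3-en-2-yl)phenyl]propan-1-ol | OC[C@H](Cc1cc(C(C)(C)C=C)c(OCC=C)cc1O[Si](C(C)C)(C(C)C)C(C)C)c1cc(C(C)(C)C=C)c(OCC=C)cc1OCC=C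
F4 | step 3 | 2-formyl-5-[(3-methylbut-2-en-1-yl)oxy]phenyl butanoate | CCCC(=O)Oc1cc(OCC=C(C)C)ccc1C=O
F5 | step 3 | 4-formyl-6-(2-methylbut-3-en-2-yl)-1,3-phenylene dibutanoate | O=Cc1cc(C(C)(C)C=C)c(OC(=O)CCC)cc1OC(=O)CCC
F6 | step 3 | 2,4-dihydroxy-5-(2-methylbut-3-en-2-yl)benzaldehyde | O=Cc1cc(C(C)(C)C=C)c(O)cc1O
F7 | step 3 | 4-(allyloxy)-2-hydroxy-5-(2-methylbut-3-en-2-yl)benzaldehyde | O=Cc1cc(C(C)(C)C=C)c(OCC=C)cc1O
F8 | step 10 | {4-(allyloxy)-5-(2-methylbut-3-en-2-yl)-2-[(triisopropylsilyl)oxy]phenyl}methyl acetate | CC(=O)OCc1cc(C(C)(C)C=C)c(OCC=C)cc1O[Si](C(C)C)(C(C)C)C(C)C
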